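**Plan**

1. Cuts: flavone ring C at O1–C2, C2–C3, C3–C4 and C4–C4a. Ring A at C8–C8a and C6–C7 (C4a–C8a re-closes pericyclically), giving a D2 silyloxyalkyne and a 3-alkoxycyclobutenone. Ring D at D2–C(alkyne), D6–aryl and D1–C(carbinol), giving (S)-5-methylcyclohex-2-enone.
2. Forward: ring D substituents are set first by aryl 1,4-addition and aldol. The D2 ketone then becomes the enol triflate, the enyne and the silyloxyalkyne; ring A is annulated onto the alkyne; ring C follows by formylation, Grignard addition, oxidation, aroyl transfer and cyclodehydration. The D1 aroyl ketone stays masked as a silylated carbinol until ring C exists, and MOM removal is last.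
3. Stereochemistry: D4 comes from (S)-pulegone. D6 is set by copper-mediated aryl addition anti to the D4 methyl. D1 is set by aldol capture of the enolate anti to the D6 aryl. The carbinol centre is disposable.
4. Enabling feature: flavone C8, the ring A carbon bonded to D2, lies between the oxygen-bearing C8a and C7. A ketene carbonyl carbon (becoming C8a–OH) and the oxygenated carbon of an ynol ether (becoming C7–OSi) end up on either side of the ynol ether's carbon-substituted alkyne carbon (C8). C5–O comes from the cyclobutenone.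
5. Locants: D1 = CH carrying the aroyl group, D2 = alkene C bonded to flavone C8, D3 = alkene CH, D4 = CH(CH3), D5 = CH2, D6 = CH carrying the 2,4-dihydroxyphenyl group. Flavone atoms have their usual numbers.

Key step: step 16

Remark: Ar1 = 2,4-bis(methoxymethoxy)-3-(3-methylbut-2-en-1-yl)phenyl; Ar2 = 2,4-bis(methoxymethoxy)phenyl; MOM = methoxymethyl, TBS = tert-butyldimethylsilyl, TIPS = triisopropylsilyl. "D-core–X" means the D1–D6 cyclohexene (D2=D3) with X on D2, CH(OTBS)Ar1 on D1, CH3 on D4 and Ar2 on D6; Ar2 is trans to both the D1 side chain and the D4 methyl, absolute configuration as in the target.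
Remark: the carbinol carbons created by the aldol and Grignard additions, the sulfur-bearing carbon of the pulegone-derived sulfide, the sp3 ring carbon of the [2+2] adduct and the diketone methine are carried as epimer mixtures and left undefined in the SMILES, because each is destroyed later.
Remark: (S)-(−)-pulegone and 3-ethoxycyclobut-2-en-1-one are taken as purchasable; rotamers about the hindered D2–C8 bond are not treated as separate compounds.

**Route**

Step 1
Reactants: 1 resorcinol
Product: 2 1,3-bis(methoxymethoxy)benzene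
Conditions: MOMCl, i-Pr2NEt, CH2Cl2, 0 °C → rt
Reagents that add atoms: chloromethyl methyl ether, COCCl
Why: O-alkylation of both phenols with the reactive α-chloro ether under amine base (acetal protection) should give the bis-MOM ether, whose two acetal groups later direct metalation.

Step 2
Reactants: 2 1,3-bis(methoxymethoxy)benzene
Product: 4 1,3-bis(methoxymethoxy)-2-(3-methylbut-2-en-1-yl)benzene, via 2,6-bis(methoxymethoxy)phenyllithium 3 (not isolated)
Conditions: n-BuLi, THF, 0 °C → rt; CuBr·SMe2 (10 mol%), prenyl bromide, −78 °C → rt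
Reagents that add atoms: prenyl bromide, CC(C)=CCBr
Why: Directed ortho-metalation occurs at the position flanked by both OMOM groups, and after transmetalation to copper the aryl nucleophile should displace bromide at the primary allylic carbon (SN2 allylation).

Step 3
Reactants: 4 1,3-bis(methoxymethoxy)-2-(3-methylbut-2-en-1-yl)benzene
Product: 6 2,4-bis(methoxymethoxy)-3-(3-methylbut-2-en-1-yl)benzaldehyde, via 2,4-bis(methoxymethoxy)-3-prenylphenyllithium 5 (not isolated)
Conditions: n-BuLi, TMEDA, THF, 0 °C; DMF, −78 °C → rt; H2O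
Reagents that add atoms: N,N-dimethylformamide, CN(C)C=O
Why: A second directed ortho-metalation can only take place next to one OMOM group, and formylation of the aryllithium with DMF should give the aldehyde.

Step 4
Reactants: 7 4-bromoresorcinol
Product: 8 1-bromo-2,4-bis(methoxymethoxy)benzene
Conditions: MOMCl, i-Pr2NEt, CH2Cl2, 0 °C → rt
Reagents that add atoms: chloromethyl methyl ether, COCCl
Why: Acetal protection of both phenols as in step 1 should give the aryl bromide that serves as source of the D6 aryl group and of the flavone B ring.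

Step 5
Reactants: 9 (S)-(−)-pulegone
Product: 10 (S)-pulegone oxide (2,2,6-trimethyl-1-oxaspiro[2.5]octan-4-one; both spiro epimers)
Conditions: 30% H2O2, LiOH, MeOH, 0 °C → rt
Reagents that add atoms: hydrogen peroxide, OO
Why: Nucleophilic (Weitz–Scheffer) epoxidation of the enone with alkaline peroxide should give the epoxy ketone without touching the methyl-bearing stereocentre.

Step 6
Reactants: 10 (S)-pulegone oxide
Product: 11 (5S)-5-methyl-2-(phenylsulfanyl)cyclohexan-1-one (C2 epimers)
Conditions: PhSH, NaH (10 mol%), THF, 66 °C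
Reagents that add atoms: thiophenol (as sodium thiophenolate), Sc1ccccc1
Why: Thiolate should open the epoxy ketone at the carbonyl-activated α-carbon, and the resulting β-alkoxide should lose acetone by retro-aldol cleavage, the enolate being protonated by thiophenol so that the thiolate is regenerated.

Step 7
Reactants: 11 (5S)-5-methyl-2-(phenylsulfanyl)cyclohexan-1-one
Product: 13 (S)-5-methylcyclohex-2-en-1-one, via α-phenylsulfinyl ketone 12 (not isolated)
Conditions: mCPBA, CH2Cl2, −78 °C; then CaCO3, PhMe, 110 °C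
Reagents that add atoms: none
Why: Sulfide oxidation followed by thermal syn-elimination of the sulfoxide can only place the double bond at C2–C3, and the C5 stereocentre from pulegone is not involved.

Step 8
Reactants: 8 1-bromo-2,4-bis(methoxymethoxy)benzene; 13 (S)-5-methylcyclohex-2-en-1-one; 6 2,4-bis(methoxymethoxy)-3-(3-methylbut-2-en-1-yl)benzaldehyde
Product: 16 (2S,3S,5S)-3-Ar2-2-[hydroxy(Ar1)methyl]-5-methylcyclohexan-1-one (carbinol epimers), via [2,4-bis(methoxymethoxy)phenyl]magnesium bromide 14 (not isolated), via bromomagnesium enolate of the 3-aryl-5-methylcyclohexanone 15 (not isolated)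
Conditions: Mg, THF, 50 °C; CuBr·SMe2 (10 mol%), 13, −78 → −30 °C; 6, −78 °C; aq. NH4Cl
Reagents that add atoms: none
Why: Copper-catalysed 1,4-addition of the aryl Grignard reagent should occur by axial attack anti to the C5 methyl (sets D6 trans to D4), and the regiodefined magnesium enolate should add to aldehyde 6 on the face opposite the new aryl group (tandem conjugate addition–aldol; sets D1 trans to D6).

Step 9
Reactants: 16 aldol adduct
Product: 17 (2S,3S,5S)-3-Ar2-2-[(tert-butyldimethylsilyloxy)(Ar1)methyl]-5-methylcyclohexan-1-one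
Conditions: TBSOTf, 2,6-lutidine, CH2Cl2, −78 → 0 °C
Reagents that add atoms: tert-butyldimethylsilyl triflate, CC(C)(C)[Si](C)(C)OS(=O)(=O)C(F)(F)F
Why: Silylation of the aldol hydroxyl with the silyl triflate at low temperature should outpace retro-aldol cleavage and blocks it in all later basic steps.

Step 10
Reactants: 17 silylated aldol ketone
Product: 19 D-core–OSO2CF3 (D2 enol triflate), via potassium D2–D3 enolate 18 (not isolated)
Conditions: KN(SiMe3)2, THF, −78 °C; PhNTf2, −78 → 0 °C
Reagents that add atoms: N-phenylbis(trifluoromethanesulfonimide), O=S(=O)(N(c1ccccc1)S(=O)(=O)C(F)(F)F)C(F)(F)F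
Why: Kinetic deprotonation by the bulky amide should take the unhindered D3 methylene proton, not the tertiary D1 proton, and O-sulfonylation of the enolate fixes the D2=D3 double bond.

Step 11
Reactants: 19 D-core–OSO2CF3; 20 ethynyltrimethylsilane
Product: 21 D-core–C≡C–SiMe3
Conditions: Pd(PPh3)4 (5 mol%), CuI (10 mol%), Et3N, DMF, rt
Reagents that add atoms: none
Why: Sonogashira coupling of an alkenyl triflate with a terminal alkyne should form the D2–C(sp) bond with retention of the double-bond position.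

Step 12
Reactants: 21 D-core–C≡C–SiMe3
Product: 22 D-core–C≡CH
Conditions: K2CO3, MeOH–THF, rt
Reagents that add atoms: none
Why: Carbonate-catalysed methanolysis cleaves the alkynyl C–Si bond selectively, while the oxygen-bound TBS group and the MOM acetals are stable to these conditions.

Step 13
Reactants: 22 D-core–C≡CH
Product: 25 D-core–C≡C–OTIPS (silyl ynol ether), via lithium acetylide 23 (not isolated), via lithium ynolate 24 (not isolated)
Conditions: n-BuLi, THF, −78 °C; LiOOt-Bu (from t-BuOOH and LiN(SiMe3)2), −78 → 0 °C; i-Pr3SiOTf, −78 °C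
Reagents that add atoms: tert-butyl hydroperoxide (as LiOOt-Bu; supplies the ynol oxygen), CC(C)(C)OO; triisopropylsilyl triflate, CC(C)[Si](C(C)C)(C(C)C)OS(=O)(=O)C(F)(F)F
Why: Electrophilic oxygen transfer from the lithium peroxide to the acetylide carbon (acetylide oxidation to an ynolate) followed by O-silylation with the hard, bulky silyl triflate should give the isolable triisopropylsilyl ynol ether.

Step 14
Reactants: 26 3-ethoxycyclobut-2-en-1-one
Product: 27 cyclobutane-1,3-dione (3-hydroxycyclobut-2-en-1-one tautomer)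
Conditions: 90% H2SO4, 0 °C; then ice–water, Et2O extraction
Reagents that add atoms: water, O
Why: Acid hydrolysis of the vinylogous ester should release the vinylogous acid, a known though sensitive compound that is used at once.

Step 15
Reactants: 27 cyclobutane-1,3-dione
Product: 28 3-(methoxymethoxy)cyclobut-2-en-1-one
Conditions: MOMCl, i-Pr2NEt, CH2Cl2, 0 °C
Reagents that add atoms: chloromethyl methyl ether, COCCl
Why: O-alkylation of the enolate of a cyclic 1,3-dione by a hard oxocarbenium-type electrophile should give the enol acetal, so that the future C5 oxygen carries the same acid-labile group as the other phenols.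

Step 16
Reactants: 25 D-core–C≡C–OTIPS; 28 3-(methoxymethoxy)cyclobut-2-en-1-one
Product: 33 D-core–[2-hydroxy-4-(methoxymethoxy)-6-(triisopropylsilyloxy)phenyl], via vinylketene 29 (not isolated), via 4-vinylcyclobutenone adduct 30 (not isolated), via dienylketene 31 (not isolated), via cyclohexadienone 32 (not isolated)
Conditions: 28 (2 equiv), PhMe, 80 → 110 °C, sealed tube
Reagents that add atoms: none
Why: Proposed new method: heat should open 28 by 4π electrocyclic ring opening (strain release) to vinylketene 29, whose electrophilic carbonyl carbon is attacked by the nucleophilic, D2-bound alkyne carbon of 25 in a [2+2] cycloaddition to give 30; 30 should reopen (4π) to dienylketene 31, which closes to 32 and tautomerises to phenol 33. The closest known reaction is the Danheiser benzannulation of cyclobutenones with trialkylsilyloxyalkynes to 3-silyloxyphenols; new here are the 3-alkoxy group on the cyclobutenone and a hindered, conjugated enyne as the ynol ether. Ring A is closed by thermal disrotatory 6π electrocyclisation (C4a–C8a) followed by enolisation, C8–C8a and C6–C7 having been made in the [2+2] step. No stereocentre is formed, and the D1, D4 and D6 centres carry no acidic hydrogen under these neutral conditions. The step needs regioselectivity (C8 between C8a and C7) and chemoselectivity for the alkyne over the alkenes; ketene–ynol ether polarity secures the first and the far higher nucleophilicity of the silyloxyalkyne the second. The three ring A oxygens should emerge differentiated: C8a–OH free, C7–OTIPS and C5–OMOM.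

Step 17
Reactants: 33 ring A phenol
Product: 34 D-core–[3-formyl-2-hydroxy-4-(methoxymethoxy)-6-(triisopropylsilyloxy)phenyl]
Conditions: MgCl2, Et3N, (CH2O)n, THF, 70 °C
Reagents that add atoms: paraformaldehyde (formaldehyde), C=O
Why: Magnesium phenoxide-directed ortho-formylation (Casnati–Skattebøl) delivers formaldehyde inside the chelate to C4a, the only free position ortho to the hydroxyl, and a second formaldehyde oxidises the hydroxymethyl intermediate to the aldehyde.

Step 18
Reactants: 34 salicylaldehyde; 35 5-bromo-2-methylpent-2-ene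
Product: 37 D-core–[2-hydroxy-3-(1-hydroxy-5-methylhex-4-en-1-yl)-4-(methoxymethoxy)-6-(triisopropylsilyloxy)phenyl], via (4-methylpent-3-en-1-yl)magnesium bromide 36 (not isolated)
Conditions: 35, Mg, THF, rt; then 34 (to 3 equiv of 36), THF, −78 → 0 °C
Reagents that add atoms: none
Why: Grignard 1,2-addition to the aldehyde (one equivalent being consumed by the phenol) should install the chain whose α-carbon becomes C3 and whose remainder becomes the 3-prenyl group.

Step 19
Reactants: 37 benzylic alcohol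
Product: 38 D-core–[2-hydroxy-4-(methoxymethoxy)-3-(5-methylhex-4-enoyl)-6-(triisopropylsilyloxy)phenyl]
Conditions: MnO2, CH2Cl2, rt
Reagents that add atoms: none
Why: MnO2 should oxidise the hydrogen-bonded benzylic carbinol to the chelated o-hydroxyaryl ketone selectively (benzylic alcohol oxidation) and leave phenol, alkenes, acetals and silyl ethers untouched.

Step 20
Reactants: 8 1-bromo-2,4-bis(methoxymethoxy)benzene
Product: 40 2,4-bis(methoxymethoxy)benzoic acid, via 2,4-bis(methoxymethoxy)phenyllithium 39 (not isolated)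
Conditions: n-BuLi, THF, −78 °C; CO2; 0.5 M HCl to pH 4, 0 °C
Reagents that add atoms: carbon dioxide, O=C=O
Why: Bromine–lithium exchange followed by carboxylation of the aryllithium should give the B-ring acid, with brief cold acidification sparing the MOM groups.

Step 21
Reactants: 38 o-hydroxyaryl ketone; 40 2,4-bis(methoxymethoxy)benzoic acid
Product: 41 D-core–[2-(Ar2-carbonyloxy)-4-(methoxymethoxy)-3-(5-methylhex-4-enoyl)-6-(triisopropylsilyloxy)phenyl]
Conditions: DCC, DMAP, CH2Cl2, rt
Reagents that add atoms: none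
Why: Steglich esterification acylates the only free hydroxyl (C8a–OH) through the acylpyridinium intermediate under conditions that keep the acid-labile groups of the acid partner.

Step 22
Reactants: 41 aryl ester
Product: 42 D-core–{2-hydroxy-4-(methoxymethoxy)-3-[2-(Ar2-carbonyl)-5-methylhex-4-enoyl]-6-(triisopropylsilyloxy)phenyl}
Conditions: LiN(SiMe3)2, THF, −78 → 0 °C; AcOH
Reagents that add atoms: none
Why: In the Baker–Venkataraman rearrangement the ketone enolate attacks the neighbouring aryl ester through a six-membered transition state, transferring the aroyl group from oxygen to carbon to give the 2-prenyl-1,3-diketone and freeing C8a–OH alone.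

Step 23
Reactants: 42 1,3-diketone
Product: 43 D-core–[2-Ar2-5-(methoxymethoxy)-3-(3-methylbut-2-en-1-yl)-4-oxo-7-(triisopropylsilyloxy)-4H-chromen-8-yl]
Conditions: PPTS (0.3 equiv), 4 Å MS, PhMe, 90 °C
Reagents that add atoms: none
Why: The free C8a hydroxyl, the only phenol ortho to the diketone, should add to the B-ring carbonyl (6-exo-trig) and the hemiketal should lose water under weak-acid catalysis (cyclodehydration to the 4-pyranone), which fixes ring D on C8 while the aprotic medium spares MOM and silyl ethers.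

Step 24
Reactants: 43 protected flavone
Product: 44 7-hydroxyflavone with free D1 carbinol (43 without both silyl groups)
Conditions: TBAF, THF, 0 °C → rt
Reagents that add atoms: none
Why: Fluoride cleaves both the phenolic TIPS ether and the secondary benzylic TBS ether (Si–F bond formation) and leaves the MOM acetals intact.

Step 25
Reactants: 44 carbinol
Product: 45 hepta-MOM ether of the target (free 7-OH; D1–C(=O)Ar1)
Conditions: Dess–Martin periodinane, NaHCO3, CH2Cl2, 0 °C → rt
Reagents that add atoms: none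
Why: Buffered Dess–Martin oxidation converts the secondary benzylic alcohol into the aroyl ketone under neutral conditions, so that the now enolisable D1 centre is neither epimerised nor the D2=D3 double bond moved into conjugation.

Step 26
Reactants: 45 hepta-MOM ether
Product: 46 CNP0314407.1 (target)
Conditions: 3 M aq. HCl, MeOH–THF, 40 °C
Reagents that add atoms: none
Why: Acid-catalysed acetal exchange with methanol should remove all seven MOM groups, and the mild temperature is chosen to limit addition of the liberated phenols to the prenyl double bonds.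

**Compound list**

1 | resorcinol | Oc1cccc(O)c1 | starting material
2 | 1,3-bis(methoxymethoxy)benzene | COCOc1cccc(OCOC)c1 | intermediate
3 | 2,6-bis(methoxymethoxy)phenyllithium | [Li]c1c(OCOC)cccc1OCOC | intermediate
4 | 1,3-bis(methoxymethoxy)-2-(3-methylbut-2-en-1-yl)benzene | CC(C)=CCc1c(OCOC)cccc1OCOC | intermediate
5 | 2,4-bis(methoxymethoxy)-3-(3-methylbut-2-en-1-yl)phenyllithium | [Li]c1ccc(OCOC)c(CC=C(C)C)c1OCOC | intermediate
6 | 2,4-bis(methoxymethoxy)-3-(3-methylbut-2-en-1-yl)benzaldehyde | CC(C)=CCc1c(OCOC)ccc(C=O)c1OCOC | intermediate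
7 | 4-bromoresorcinol | Oc1ccc(Br)c(O)c1 | starting material
8 | 1-bromo-2,4-bis(methoxymethoxy)benzene | COCOc1ccc(Br)c(OCOC)c1 | intermediate
9 | (S)-(−)-pulegone | CC(C)=C1CC[C@H](C)CC1=O | starting material
10 | (S)-pulegone oxide (spiro epimers) | CC1(C)OC12CC[C@H](C)CC2=O | intermediate
11 | (5S)-5-methyl-2-(phenylsulfanyl)cyclohexan-1-one (C2 epimers) | O=C1C[C@@H](C)CCC1Sc1ccccc1 | intermediate
12 | (5S)-5-methyl-2-(phenylsulfinyl)cyclohexan-1-one | O=C1C[C@@H](C)CCC1S(=O)c1ccccc1 | intermediate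
13 | (S)-5-methylcyclohex-2-en-1-one | O=C1C[C@@H](C)CC=C1 | intermediate
14 | [2,4-bis(methoxymethoxy)phenyl]magnesium bromide | COCOc1ccc([Mg]Br)c(OCOC)c1 | intermediate
15 | bromomagnesium enolate of trans-3-Ar2-5-methylcyclohexanone | C1=C(O[Mg]Br)C[C@@H](C)C[C@@H]1c1ccc(OCOC)cc1OCOC | intermediate
16 | (2S,3S,5S)-3-Ar2-2-[hydroxy(Ar1)methyl]-5-methylcyclohexan-1-one (carbinol epimers) | CC(C)=CCc1c(OCOC)ccc(C(O)[C@H]2C(=O)C[C@@H](C)C[C@@H]2c2ccc(OCOC)cc2OCOC)c1OCOC | intermediate
17 | (2S,3S,5S)-3-Ar2-2-[(TBS-oxy)(Ar1)methyl]-5-methylcyclohexan-1-one | CC(C)=CCc1c(OCOC)ccc(C(O[Si](C)(C)C(C)(C)C)[C@H]2C(=O)C[C@@H](C)C[C@@H]2c2ccc(OCOC)cc2OCOC)c1OCOC | intermediate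
18 | D-core–OK (potassium D2–D3 enolate) | CC(C)=CCc1c(OCOC)ccc(C(O[Si](C)(C)C(C)(C)C)[C@H]2C(O[K])=C[C@@H](C)C[C@@H]2c2ccc(OCOC)cc2OCOC)c1OCOC | intermediate
19 | D-core–OSO2CF3 (D2 enol triflate) | CC(C)=CCc1c(OCOC)ccc(C(O[Si](C)(C)C(C)(C)C)[C@H]2C(OS(=O)(=O)C(F)(F)F)=C[C@@H](C)C[C@@H]2c2ccc(OCOC)cc2OCOC)c1OCOC | intermediate
20 | ethynyltrimethylsilane | C#C[Si](C)(C)C | starting material
21 | D-core–C≡C–SiMe3 | CC(C)=CCc1c(OCOC)ccc(C(O[Si](C)(C)C(C)(C)C)[C@H]2C(C#C[Si](C)(C)C)=C[C@@H](C)C[C@@H]2c2ccc(OCOC)cc2OCOC)c1OCOC | intermediate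
22 | D-core–C≡CH | CC(C)=CCc1c(OCOC)ccc(C(O[Si](C)(C)C(C)(C)C)[C@H]2C(C#C)=C[C@@H](C)C[C@@H]2c2ccc(OCOC)cc2OCOC)c1OCOC | intermediate
23 | D-core–C≡CLi (lithium acetylide) | CC(C)=CCc1c(OCOC)ccc(C(O[Si](C)(C)C(C)(C)C)[C@H]2C(C#C[Li])=C[C@@H](C)C[C@@H]2c2ccc(OCOC)cc2OCOC)c1OCOC | intermediate
24 | D-core–C≡C–OLi (lithium ynolate) | CC(C)=CCc1c(OCOC)ccc(C(O[Si](C)(C)C(C)(C)C)[C@H]2C(C#CO[Li])=C[C@@H](C)C[C@@H]2c2ccc(OCOC)cc2OCOC)c1OCOC | intermediate
25 | D-core–C≡C–OTIPS (silyl ynol ether) | CC(C)=CCc1c(OCOC)ccc(C(O[Si](C)(C)C(C)(C)C)[C@H]2C(C#CO[Si](C(C)C)(C(C)C)C(C)C)=C[C@@H](C)C[C@@H]2c2ccc(OCOC)cc2OCOC)c1OCOC | intermediate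
26 | 3-ethoxycyclobut-2-en-1-one | CCOC1=CC(=O)C1 | starting material
27 | cyclobutane-1,3-dione | O=C1CC(=O)C1 | intermediate
28 | 3-(methoxymethoxy)cyclobut-2-en-1-one | COCOC1=CC(=O)C1 | intermediate
29 | 3-(methoxymethoxy)buta-1,3-dien-1-one (vinylketene) | COCOC(=C)C=C=O | intermediate
30 | 2-(D-core)-4-[1-(methoxymethoxy)ethenyl]-3-(triisopropylsilyloxy)cyclobut-2-en-1-one | CC(C)=CCc1c(OCOC)ccc(C(O[Si](C)(C)C(C)(C)C)[C@H]2C(C3=C(O[Si](C(C)C)(C(C)C)C(C)C)C(C(=C)OCOC)C3=O)=C[C@@H](C)C[C@@H]2c2ccc(OCOC)cc2OCOC)c1OCOC | intermediate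
31 | 2-(D-core)-5-(methoxymethoxy)-3-(triisopropylsilyloxy)hexa-1,3,5-trien-1-one (dienylketene) | CC(C)=CCc1c(OCOC)ccc(C(O[Si](C)(C)C(C)(C)C)[C@H]2C(C(=C=O)C(O[Si](C(C)C)(C(C)C)C(C)C)=CC(=C)OCOC)=C[C@@H](C)C[C@@H]2c2ccc(OCOC)cc2OCOC)c1OCOC | intermediate
32 | 2-(D-core)-5-(methoxymethoxy)-3-(triisopropylsilyloxy)cyclohexa-2,4-dien-1-one | CC(C)=CCc1c(OCOC)ccc(C(O[Si](C)(C)C(C)(C)C)[C@H]2C(C3=C(O[Si](C(C)C)(C(C)C)C(C)C)C=C(OCOC)CC3=O)=C[C@@H](C)C[C@@H]2c2ccc(OCOC)cc2OCOC)c1OCOC | intermediate
33 | D-core–[2-hydroxy-4-(methoxymethoxy)-6-(triisopropylsilyloxy)phenyl] | CC(C)=CCc1c(OCOC)ccc(C(O[Si](C)(C)C(C)(C)C)[C@H]2C(c3c(O)cc(OCOC)cc3O[Si](C(C)C)(C(C)C)C(C)C)=C[C@@H](C)C[C@@H]2c2ccc(OCOC)cc2OCOC)c1OCOC | intermediate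
34 | D-core–[3-formyl-2-hydroxy-4-(methoxymethoxy)-6-(triisopropylsilyloxy)phenyl] | CC(C)=CCc1c(OCOC)ccc(C(O[Si](C)(C)C(C)(C)C)[C@H]2C(c3c(O)c(C=O)c(OCOC)cc3O[Si](C(C)C)(C(C)C)C(C)C)=C[C@@H](C)C[C@@H]2c2ccc(OCOC)cc2OCOC)c1OCOC | intermediate
35 | 5-bromo-2-methylpent-2-ene | CC(C)=CCCBr | starting material
36 | (4-methylpent-3-en-1-yl)magnesium bromide | CC(C)=CCC[Mg]Br | intermediate
37 | D-core–[2-hydroxy-3-(1-hydroxy-5-methylhex-4-en-1-yl)-4-(methoxymethoxy)-6-(triisopropylsilyloxy)phenyl] (carbinol epimers) | CC(C)=CCc1c(OCOC)ccc(C(O[Si](C)(C)C(C)(C)C)[C@H]2C(c3c(O)c(C(O)CCC=C(C)C)c(OCOC)cc3O[Si](C(C)C)(C(C)C)C(C)C)=C[C@@H](C)C[C@@H]2c2ccc(OCOC)cc2OCOC)c1OCOC | intermediate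
38 | D-core–[2-hydroxy-4-(methoxymethoxy)-3-(5-methylhex-4-enoyl)-6-(triisopropylsilyloxy)phenyl] | CC(C)=CCc1c(OCOC)ccc(C(O[Si](C)(C)C(C)(C)C)[C@H]2C(c3c(O)c(C(=O)CCC=C(C)C)c(OCOC)cc3O[Si](C(C)C)(C(C)C)C(C)C)=C[C@@H](C)C[C@@H]2c2ccc(OCOC)cc2OCOC)c1OCOC | intermediate
39 | 2,4-bis(methoxymethoxy)phenyllithium | [Li]c1ccc(OCOC)cc1OCOC | intermediate
40 | 2,4-bis(methoxymethoxy)benzoic acid | COCOc1ccc(C(=O)O)c(OCOC)c1 | intermediate
41 | D-core–[2-(Ar2-carbonyloxy)-4-(methoxymethoxy)-3-(5-methylhex-4-enoyl)-6-(triisopropylsilyloxy)phenyl] | CC(C)=CCc1c(OCOC)ccc(C(O[Si](C)(C)C(C)(C)C)[C@H]2C(c3c(OC(=O)c4ccc(OCOC)cc4OCOC)c(C(=O)CCC=C(C)C)c(OCOC)cc3O[Si](C(C)C)(C(C)C)C(C)C)=C[C@@H](C)C[C@@H]2c2ccc(OCOC)cc2OCOC)c1OCOC | intermediate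
42 | D-core–{2-hydroxy-4-(methoxymethoxy)-3-[2-(Ar2-carbonyl)-5-methylhex-4-enoyl]-6-(triisopropylsilyloxy)phenyl} (methine epimers) | CC(C)=CCc1c(OCOC)ccc(C(O[Si](C)(C)C(C)(C)C)[C@H]2C(c3c(O)c(C(=O)C(CC=C(C)C)C(=O)c4ccc(OCOC)cc4OCOC)c(OCOC)cc3O[Si](C(C)C)(C(C)C)C(C)C)=C[C@@H](C)C[C@@H]2c2ccc(OCOC)cc2OCOC)c1OCOC | intermediate
43 | D-core–[2-Ar2-5-(methoxymethoxy)-3-(3-methylbut-2-en-1-yl)-4-oxo-7-(triisopropylsilyloxy)-4H-chromen-8-yl] | CC(C)=CCc1c(OCOC)ccc(C(O[Si](C)(C)C(C)(C)C)[C@H]2C(c3c(O[Si](C(C)C)(C(C)C)C(C)C)cc(OCOC)c4c(=O)c(CC=C(C)C)c(-c5ccc(OCOC)cc5OCOC)oc34)=C[C@@H](C)C[C@@H]2c2ccc(OCOC)cc2OCOC)c1OCOC | intermediate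
44 | 7-hydroxyflavone with D1–CH(OH)Ar1 (43 without TBS and TIPS; carbinol epimers) | CC(C)=CCc1c(OCOC)ccc(C(O)[C@H]2C(c3c(O)cc(OCOC)c4c(=O)c(CC=C(C)C)c(-c5ccc(OCOC)cc5OCOC)oc34)=C[C@@H](C)C[C@@H]2c2ccc(OCOC)cc2OCOC)c1OCOC | intermediate
45 | hepta-MOM ether of the target (free 7-OH; D1 R, D4 S, D6 S) | CC(C)=CCc1c(OCOC)ccc(C(=O)[C@H]2C(c3c(O)cc(OCOC)c4c(=O)c(CC=C(C)C)c(-c5ccc(OCOC)cc5OCOC)oc34)=C[C@@H](C)C[C@@H]2c2ccc(OCOC)cc2OCOC)c1OCOC | intermediate
46 | CNP0314407.1 (D1 R, D4 S, D6 S) | CC(C)=CCc1c(O)ccc(C(=O)[C@H]2C(c3c(O)cc(O)c4c(=O)c(CC=C(C)C)c(-c5ccc(O)cc5O)oc34)=C[C@@H](C)C[C@@H]2c2ccc(O)cc2O)c1O | target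

**Step count and risks**

Total step count: 26. Longest linear sequence: 19 steps (steps 5–13, 16–19 and 21–26 from (S)-pulegone; the resorcinol branch through steps 1–3 and 8 is equally long).

Steps most likely to fail:

1. Step 16 (proposed new method). The alkoxy-substituted vinylketene may dimerise, or acylate the newly formed phenol, faster than the hindered silyloxyalkyne intercepts it, and the ynol ether may decompose on prolonged heating. Fallback by known cross-coupling, setting out from 19 and returning at 34: Miyaura borylation of 19 (B2pin2, PdCl2(dppf), KOAc, dioxane, 80 °C) would give the D2 pinacol boronate F1. Separately, commercial 2,4,6-trihydroxybenzaldehyde would be silylated at its non-chelated 4-hydroxyl (TIPSCl, imidazole) to 2,6-dihydroxy-4-(triisopropylsilyloxy)benzaldehyde F2. Mono-protection (MOMCl, i-Pr2NEt; the second hydroxyl stays chelated) would give 2-hydroxy-6-(methoxymethoxy)-4-(triisopropylsilyloxy)benzaldehyde F3. Iodination ortho to the remaining hydroxyl (BnMe3N·ICl2, NaHCO3, CH2Cl2–MeOH; the para position lies between two protected oxygens and is the more hindered) would give aryl iodide F4. Suzuki–Miyaura coupling of F1 with F4 (Pd(OAc)2, SPhos, K3PO4, dioxane–H2O, 80 °C) would give salicylaldehyde 34, and the route resumes at step 18.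

2. Step 13. Oxygen transfer from LiOOt-Bu to the hindered, conjugated lithium acetylide may be incomplete, and the ynolate may be silylated on carbon or the ynol ether hydrolysed during isolation. Fallback by ester homologation, setting out from 19 and returning at 25: methoxycarbonylation of 19 (Pd(OAc)2, dppp, CO, MeOH, Et3N, DMF, 60 °C) would give the D2 methyl ester F5. Kowalski homologation (LiCHBr2 from CH2Br2 and lithium 2,2,6,6-tetramethylpiperidide, THF, −78 °C; then n-BuLi, −78 → 0 °C) would rearrange F5 to the same lithium ynolate 24, which is silylated in the flask with i-Pr3SiOTf to 25. Steps 11–13 are replaced.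

3. Step 23. The acid may ionise the electron-rich benzylic silyl ether or strip MOM groups before the hindered hemiketal dehydrates, which would open competing ring closures through the C5 oxygen or the B-ring oxygen. Fallback by unmasking first and closing ring C together with the deprotection, setting out from 42 and returning at 46: TBAF would desilylate 42 to diketone F6 (free D1 carbinol and C7–OH). MnO2, which is inert to the diketone and the chelated phenol, would oxidise the benzylic carbinol to aroyl ketone F7. Methanolic HCl (MeOH–THF, 40 °C) should then cyclodehydrate F7 through the already free C8a hydroxyl before the C5 and B-ring acetals are lost, and remove all seven MOM groups to give 46.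

Further compounds

F1 | step 16 | D-core–B(pin) (D2 pinacol boronate) | CC(C)=CCc1c(OCOC)ccc(C(O[Si](C)(C)C(C)(C)C)[C@H]2C(B3OC(C)(C)C(C)(C)O3)=C[C@@H](C)C[C@@H]2c2ccc(OCOC)cc2OCOC)c1OCOC
F2 | step 16 | 2,6-dihydroxy-4-(triisopropylsilyloxy)benzaldehyde | O=Cc1c(O)cc(O[Si](C(C)C)(C(C)C)C(C)C)cc1O
F3 | step 16 | 2-hydroxy-6-(methoxymethoxy)-4-(triisopropylsilyloxy)benzaldehyde | O=Cc1c(O)cc(O[Si](C(C)C)(C(C)C)C(C)C)cc1OCOC
F4 | step 16 | 2-hydroxy-3-iodo-6-(methoxymethoxy)-4-(triisopropylsilyloxy)benzaldehyde | O=Cc1c(O)c(I)c(O[Si](C(C)C)(C(C)C)C(C)C)cc1OCOC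
F5 | step 13 | D-core–CO2CH3 (D2 methyl ester) | CC(C)=CCc1c(OCOC)ccc(C(O[Si](C)(C)C(C)(C)C)[C@H]2C(C(=O)OC)=C[C@@H](C)C[C@@H]2c2ccc(OCOC)cc2OCOC)c1OCOC
F6 | step 23 | desilylated diketone (42 without TBS and TIPS) | CC(C)=CCc1c(OCOC)ccc(C(O)[C@H]2C(c3c(O)c(C(=O)C(CC=C(C)C)C(=O)c4ccc(OCOC)cc4OCOC)c(OCOC)cc3O)=C[C@@H](C)C[C@@H]2c2ccc(OCOC)cc2OCOC)c1OCOC
F7 | step 23 | D1 aroyl ketone of F6 | CC(C)=CCc1c(OCOC)ccc(C(=O)[C@H]2C(c3c(O)c(C(=O)C(CC=C(C)C)C(=O)c4ccc(OCOC)cc4OCOC)c(OCOC)cc3O)=C[C@@H](C)C[C@@H]2c2ccc(OCOC)cc2OCOC)c1OCOC
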